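## Structural features

The target is a 3,4-dihydroisocoumarin lactol in which a pentasubstituted benzene (ring A: C4a, C5 methyl, C6 methoxy, C7 H, C8 hydroxyl, C8a) is fused to a six-membered hydroxy-lactone (C1 carbonyl, O2, hemiketal C3, methine C4). C3 carries a hydroxyl and a CH2O group esterified by ring B, 2,4-dihydroxy-5,6-dimethylbenzoic acid, whose carboxyl lies between a hydroxyl and a methyl group. The two stereocentres are neighbours: C4 (S) is a benzylic methine whose methyl is peri to the C5 methyl, and C3 (R) is the anomeric carbon. C3 can open to the δ-keto acid and close again, so its configuration follows from an equilibrium governed by C4; C4 is therefore the only centre that must be built, and because it is α to the ketone in the open form it is also the centre that can be lost. The fragile points are the lactol (acid dehydrates it across C3–C4 to an isocoumarin, alcohols turn it into a pseudo-ester), the crowded aryl ester between the two halves, and three free phenols. The real difficulty is to assemble the crowded ring A next to a C4 centre of fixed configuration, and to raise C3 to the ketone level late without epimerising C4 and without letting the C3 oxygen close onto C1 while it is still an alcohol. Ring A shows the 1,3-alternating pattern of a folded tetraketide (carboxyl carbon C1 on C8a, oxygen on C8 and C6, carbon substituents on C5 and C4a); the key step uses this by forming the C4a–C8a bond through aldol closure of an open-chain 3,5,7-triketo ester released from a diketo-dioxinone.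

## Logic of the disconnections

**25 ⇒ 24.** The hemiketal bond O2–C3 and four O–CH2Ph bonds are cut. The lactol is only the closed form of a δ-keto acid, so C3 needs no stereocontrol, and one hydrogenolysis can free the C1 acid and all three phenols. The forward step must be neutral and aprotic: acid would dehydrate the lactol, and the open keto acid has C4 α to a ketone.

**24 ⇒ 23.** The C3 carbonyl is taken back to a secondary alcohol. A C3 ketone cannot be carried earlier, because in 10 it would make C4 the central carbon of a β-dicarbonyl and the centre would racemise. The forward oxidation must run without amine base, on an alcohol flanked by the benzylic centre.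

**23 ⇒ 17 + 21 (through 22).** The ester C(=O)–O bond at the primary oxygen is cut, which divides the molecule into two arene halves of similar size. 21 goes back through 20 and 19 to 18 by cutting the bond between ring B and its carboxyl carbon (formylation para to one hydroxyl and ortho to the other, then oxidation). The forward acylation must distinguish primary from secondary hydroxyl with a di-ortho-substituted acyl chloride, and must be faster than attack of the C3 hydroxyl on the C1 ester.

**17 ⇒ 16 ⇒ 15 ⇒ 14.** The acetonide C–O bonds, the C8 O–benzyl bond and the C6 O–methyl bond are removed in turn. This leaves a resorcylate whose two phenols differ by chelation: the C8 hydroxyl is hydrogen-bonded to the ester and the C6 hydroxyl is not. The forward steps need mono-methylation at C6, then benzylation at C8, which also shields the C1 ester before the diol is released.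

**14 ⇒ 10 + 11 (through 13 and 12).** The C4a–C8a bond of ring A and the C1–O bond of the benzyl ester are cut. The pentasubstituted arene becomes a linear chain in which every ring A substituent is already encoded, and no stereocentre has to be made. The forward step must fold by aldol and not by Claisen condensation, must leave C4 untouched, and must avoid strong acid because of the acetonide.

**10 ⇒ 9 + 6.** The C4a–C5 bond is cut (Claisen-type acylation). The C4 stereocentre now lives in a small chiral fragment and the rest is an achiral dioxinone. The forward step needs the dianion of 9 to react at its terminal carbon and to acylate faster than it deprotonates 6.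

**9 ⇒ 7 + 8.** The C6–C7 bond is cut, a vinylogous acylation of a dioxinone dienolate. Both partners are commercial. The product is more acidic than the starting dioxinone, so the forward step needs excess dienolate.

**6 ⇒ 5 ⇒ 4 ⇒ 3 ⇒ 2 ⇒ 1.** The acyl–imidazole bond, the acetonide, the C–H bonds of the primary carbinol and finally the C4–CH3 bond are removed, which leads to a chiral-pool hydroxy diester. Its carbinol centre controls the methylation and is erased later at the oxidation stage. The forward alkylation must be anti-selective and the minor syn isomer must be removed, because after oxidation of C3 it would end as the enantiomer of the target.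

## Other disconnections considered

**Alternative 1:** The cut is at C1–O2 and O2–C3 of the benzylated lactol A1, with C1 joined directly to C3 instead; this leads to the 2-hydroxy-indan-1-one A2, which already carries the ring B ester on its CH2O group. Forward, periodic acid would cleave the tertiary α-ketol of A2 between carbonyl and carbinol carbon into the aryl carboxylic acid and the C3 ketone, which close at once to A1; a peracid would reach A1 by oxygen insertion.
- In its favour: acid and ketone are born together at the final oxidation level, so no alcohol next to C4 has to be oxidised and no C3 hydroxyl ever faces a C1 ester. Until the cleavage C4 is β, not α, to a carbonyl. On the security of C4 and on the lactonisation problem this plan is better than the chosen one.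
- Against it: A2 needs a five-membered ring on an already pentasubstituted arene, a quaternary carbinol bearing a neopentyl-type ester, and an enantioselective introduction of the methyl-bearing centre next to a peri methyl group. The peracid variant must make the quaternary carbon migrate in competition with a very electron-rich aryl group; the periodic acid variant is selective but tertiary ketols cleave slowly.
- Comparison: the endgame length is equal (A1 still needs hydrogenolysis), but the way to A2 should cost clearly more steps than the way to 10, and its stereocentre rests on a catalytic asymmetric step on a hindered substrate instead of a chiral-pool alkylation. On step economy the chosen plan is ahead.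

**Alternative 2:** The cut is at C1'–C2' and C5'–C6' of ring B. Forward, the 1,3-dioxygenated silyloxy diene A5 would add to the but-2-ynoate ester A4 of the ring A hydroxymethyl ketone, and loss of methanol would aromatise the adduct to keto ester A3 with both ring B phenols free.
- In its favour: the primary alcohol is acylated with a small acid instead of a di-ortho-substituted benzoic acid, and ring B needs no protecting groups. On these two points it is better than the chosen plan. The regiochemistry follows from the polarisation of A4 and A5.
- Against it: it says nothing about ring A or C4, so A4 still has to come from a ring A synthesis such as the chosen one. The cycloaddition needs heat and is run on the compound that holds the enolisable C4 centre beside the C3 ketone. A5 is a silyl ketene acetal that can also attack that ketone or add in Michael fashion without closing. Benzannulations of alkynoates of this kind usually give moderate material balance, here spent on the most advanced intermediate.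
- Comparison: on step count it is equal or slightly better (one cycloaddition in place of the three steps to 21). On risk it is worse: the chosen plan makes its demanding C–C bond before any epimerisable ketone exists and attaches ring B by ordinary acyl substitution.

**Alternative 3:** The cut is at C4a–C5 and C8–C8a of ring A. Forward, the 1,3-dimethoxy-1-silyloxy diene A8 would add to the chiral alkynoate A7, which carries C4 at its propargylic carbon and the ring B ester on the primary oxygen, and loss of methanol would give the ring A benzyl salicylate A6.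
- In its favour: the C6 methoxy group arrives with A8, so no selective phenol methylation is needed (better than the chosen plan). C4 is propargylic and never α to a ketone before the arene exists (better than in 10). The two side-chain oxygens are differentiated on a small fragment, so no diol has to be handled next to the C1 ester (also better).
- Against it: the ring is closed by an intermolecular cycloaddition between an alkynoate with a branched propargylic carbon and a diene substituted at its reacting terminus, which must create four contiguous ring substituents at once. It needs heat, depends on the geometry of the terminal methyl in A8, and A7 can isomerise to an allenoate under base. A7 needs its own multi-step synthesis, including the hindered ring B ester.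
- Comparison: both plans build ring A last from an acyclic chiral fragment and are about equal in step count. The chosen plan closes the ring intramolecularly under mild base with aromatisation as driving force, which is the more dependable ring formation for this crowded substitution pattern, at the price of a C4 centre that is α to a ketone in the precursor.

Key step: step 8

Remark on the chemistry (assumption): C3 is taken to be under thermodynamic control through the open keto acid, the 3R epimer (anomeric hydroxyl axial and trans to the pseudo-axial C4 methyl, acyloxymethyl equatorial) being the favoured form, so the route builds only C4.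

Remark on the structures: the planned key-step precursor 10, its product 14 and the target agree atom by atom and in configuration, and no correction is needed; the C4 descriptor changes from R (2 to 13) to S (14 onward) only through the CIP priorities, not by inversion.

## Route

Step 1
Reactants: 1 dimethyl (S)-malate
Product: 2 dimethyl (2S,3R)-2-hydroxy-3-methylbutanedioate
Conditions: LiN(iPr)2 (2.1 equiv), THF, −78 → −20 °C; MeI, −78 → 0 °C; aq. NH4Cl
Reagents that add atoms: iodomethane, CI
Why: Fráter–Seebach alkylation: the dilithium alkoxide enolate is held in a chelate and iodomethane attacks the enolate face anti to the carbon substituent of the carbinol centre, which sets the new centre as R (anti isomer) by substrate control. The minor syn isomer must be removed here or at 4, because after the later oxidation of the carbinol it would end as the enantiomer of the target.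

Step 2
Reactants: 2 dimethyl (2S,3R)-2-hydroxy-3-methylbutanedioate
Product: 3 methyl (2R,3S)-3,4-dihydroxy-2-methylbutanoate
Conditions: BH3·SMe2, NaBH4 (5 mol%), THF, 0 °C → rt; MeOH
Reagents that add atoms: none
Why: Hydroxyl-directed borane reduction: the alkoxyborane formed at the free hydroxyl delivers hydride through a five-membered chelate to the neighbouring ester only, so the distal ester stays; neither stereocentre is touched.

Step 3
Reactants: 3 methyl (2R,3S)-3,4-dihydroxy-2-methylbutanoate
Product: 4 methyl (2R)-2-[(4S)-2,2-dimethyl-1,3-dioxolan-4-yl]propanoate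
Conditions: Me2C(OMe)2, TsOH·H2O (cat.), acetone, rt
Reagents that add atoms: 2,2-dimethoxypropane, COC(C)(C)OC
Why: Acid-catalysed transacetalisation of the terminal 1,2-diol, which should be faster than lactonisation of the primary hydroxyl onto the ester; the dioxolane is stable to the strong bases, nucleophiles and heating that follow.

Step 4
Reactants: 4 methyl (2R)-2-[(4S)-2,2-dimethyl-1,3-dioxolan-4-yl]propanoate
Product: 5 (2R)-2-[(4S)-2,2-dimethyl-1,3-dioxolan-4-yl]propanoic acid
Conditions: LiOH·H2O, THF/H2O, 0 °C; then 1 M HCl to pH 4, 0 °C
Reagents that add atoms: lithium hydroxide, [Li+].[OH-]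
Why: Ester saponification; the carboxylate formed does not enolise, so the α-centre should hold, and brief cold acidification to pH 4 spares the acetonide.

Step 5
Reactants: 5 (2R)-2-[(4S)-2,2-dimethyl-1,3-dioxolan-4-yl]propanoic acid
Product: 6 (2R)-2-[(4S)-2,2-dimethyl-1,3-dioxolan-4-yl]-1-(imidazol-1-yl)propan-1-one
Conditions: 1,1'-carbonyldiimidazole (1.1 equiv), CH2Cl2, rt; cold water wash
Reagents that add atoms: 1,1'-carbonyldiimidazole, O=C(n1ccnc1)n1ccnc1
Why: Acyl transfer from carbonyldiimidazole with loss of CO2 gives the acyl imidazole under neutral conditions; the imidazole set free is washed out so that it cannot protonate the dianion in step 7.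

Step 6
Reactants: 7 2,2,6-trimethyl-4H-1,3-dioxin-4-one; 8 propanoyl chloride
Product: 9 2,2-dimethyl-6-(2-oxobutyl)-4H-1,3-dioxin-4-one
Conditions: 7 (2 equiv), LiN(SiMe3)2 (2 equiv), THF, −78 °C; then 8 (1 equiv), −78 °C
Reagents that add atoms: none
Why: Vinylogous Claisen acylation: deprotonation of the C6 methyl gives the lithium dienolate, which is C-acylated at the exocyclic carbon; the second equivalent of dienolate takes up the proton of the more acidic product.

Step 7
Reactants: 9 2,2-dimethyl-6-(2-oxobutyl)-4H-1,3-dioxin-4-one; 6 (2R)-2-[(4S)-2,2-dimethyl-1,3-dioxolan-4-yl]-1-(imidazol-1-yl)propan-1-one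
Product: 10 6-[(5R)-5-[(4S)-2,2-dimethyl-1,3-dioxolan-4-yl]-3-methyl-2,4-dioxohexyl]-2,2-dimethyl-4H-1,3-dioxin-4-one (mixture of C3 epimers and enol forms)
Conditions: 9 (2 equiv), LiN(iPr)2 (4.1 equiv), THF, −78 °C; Et2Zn; then 6 (1 equiv), −78 → −10 °C; aq. NH4Cl
Reagents that add atoms: none
Why: Crossed Claisen acylation of a β-dicarbonyl dianion: the second deprotonation of 9 occurs at the ethyl CH2, the less stabilised and more nucleophilic site, and after transmetalation to the less basic zinc enolate this carbon attacks the acyl imidazole. The new β-diketone is deprotonated at once at its central carbon, which keeps the adjacent stereocentre from enolising.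

Step 8
Reactants: 10 6-[(5R)-5-[(4S)-2,2-dimethyl-1,3-dioxolan-4-yl]-3-methyl-2,4-dioxohexyl]-2,2-dimethyl-4H-1,3-dioxin-4-one; 11 benzyl alcohol
Product: 14 benzyl 6-[(1S)-1-[(4S)-2,2-dimethyl-1,3-dioxolan-4-yl]ethyl]-2,4-dihydroxy-5-methylbenzoate, via acylketene 12 (not isolated), via benzyl triketo ester 13 (not isolated)
Conditions: 11 (1.5 equiv), PhMe, 110 °C; then Et3N, CH2Cl2, rt; AcOH wash
Reagents that add atoms: none
Why: Heating 10 causes a retro-hetero-Diels–Alder loss of acetone to acylketene 12, which 11 traps at the ketene carbon to give β-keto ester 13; the excess of 11 should outrun capture of the ketene by an enol oxygen of the chain. With Et3N the C8a methylene, activated by the ester and the C8 ketone, adds as its enolate to the C4a ketone in a six-membered (enolendo)-exo-trig aldol closure that forms the C4a–C8a bond and ring A. E1cB loss of the tertiary hydroxyl and enolisation of the C6 and C8 carbonyls then give the arene, and aromatisation makes the sequence irreversible. The closest known reaction type is alcohol trapping of acylketenes from diketo-dioxinones followed by aldol aromatisation of the triketo esters to resorcylates. No stereocentre is created; the stereogenic C5 of 10 becomes an sp2 carbon. Aldol rather than Claisen folding is needed, and the C5 methyl secures it: attack of C5 on the ester carbonyl would give a ring with a quaternary C5 that cannot aromatise. The C4 centre must survive, and it should: its hydrogen is α to one carbonyl only and far less acidic than the β-dicarbonyl sites the amine engages, and the C4a carbonyl is held in the enolised β-diketone, so neither epimerisation nor β-elimination of the dioxolane oxygen is expected; no mineral acid is used, so the acetonide stays.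

Step 9
Reactants: 14 benzyl 6-[(1S)-1-[(4S)-2,2-dimethyl-1,3-dioxolan-4-yl]ethyl]-2,4-dihydroxy-5-methylbenzoate
Product: 15 benzyl 6-[(1S)-1-[(4S)-2,2-dimethyl-1,3-dioxolan-4-yl]ethyl]-2-hydroxy-4-methoxy-5-methylbenzoate
Conditions: MeI (1.1 equiv), K2CO3, acetone, rt
Reagents that add atoms: iodomethane, CI
Why: Williamson etherification under weak base: the C6 hydroxyl, para to the ester and not hydrogen-bonded, is the more acidic and more accessible phenol, while the C8 hydroxyl is chelated to the ester carbonyl, so one equivalent of iodomethane should give the C6 methyl ether.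

Step 10
Reactants: 15 benzyl 6-[(1S)-1-[(4S)-2,2-dimethyl-1,3-dioxolan-4-yl]ethyl]-2-hydroxy-4-methoxy-5-methylbenzoate
Product: 16 benzyl 2-(benzyloxy)-6-[(1S)-1-[(4S)-2,2-dimethyl-1,3-dioxolan-4-yl]ethyl]-4-methoxy-5-methylbenzoate
Conditions: BnBr, Cs2CO3, DMF, rt → 50 °C
Reagents that add atoms: benzyl bromide, BrCc1ccccc1
Why: Williamson benzylation of the chelated phenol as its caesium salt. The benzyl ether removes the hydrogen bond that activates the C1 ester and twists the ester out of the ring plane, which protects it from the side-chain hydroxyl in steps 11 and 15 and keeps the phenol out of the acylation and oxidation; it is removed in step 17 at no extra cost.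

Step 11
Reactants: 16 benzyl 2-(benzyloxy)-6-[(1S)-1-[(4S)-2,2-dimethyl-1,3-dioxolan-4-yl]ethyl]-4-methoxy-5-methylbenzoate
Product: 17 benzyl 2-(benzyloxy)-6-[(2S,3S)-3,4-dihydroxybutan-2-yl]-4-methoxy-5-methylbenzoate
Conditions: AcOH/H2O/THF (3:1:1), rt
Reagents that add atoms: none
Why: Acid-catalysed hydrolysis of a terminal dioxolane under mild aqueous acetic acid, to which benzyl ethers and the di-ortho-substituted benzyl ester are stable; the diol is used at once because its secondary hydroxyl could slowly lactonise onto C1.

Step 12
Reactants: 18 4,5-dimethylbenzene-1,3-diol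
Product: 19 2,4-dihydroxy-5,6-dimethylbenzaldehyde
Conditions: POCl3, DMF, 0 °C → rt; then H2O, 50 °C
Reagents that add atoms: N,N-dimethylformamide, CN(C)C=O; water, O
Why: Vilsmeier–Haack formylation: the chloroiminium ion attacks the only ring position para to one hydroxyl and ortho to the other, as in the formylation of orcinol, and hydrolysis of the iminium salt gives the aldehyde.

Step 13
Reactants: 19 2,4-dihydroxy-5,6-dimethylbenzaldehyde
Product: 20 2,4-bis(benzyloxy)-5,6-dimethylbenzaldehyde
Conditions: BnBr (2.5 equiv), K2CO3, DMF, 60 °C
Reagents that add atoms: benzyl bromide, BrCc1ccccc1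
Why: Double Williamson benzylation; heating in DMF is needed for the hydroxyl chelated to the aldehyde.

Step 14
Reactants: 20 2,4-bis(benzyloxy)-5,6-dimethylbenzaldehyde
Product: 21 2,4-bis(benzyloxy)-5,6-dimethylbenzoic acid
Conditions: NaClO2, NaH2PO4, 2-methyl-2-butene, tBuOH/H2O, rt
Reagents that add atoms: sodium chlorite, [Na+].[O-]Cl=O
Why: Pinnick oxidation: chlorous acid oxidises the aldehyde and 2-methyl-2-butene scavenges the hypochlorous acid formed, so the electron-rich ring should not be chlorinated.

Step 15
Reactants: 17 benzyl 2-(benzyloxy)-6-[(2S,3S)-3,4-dihydroxybutan-2-yl]-4-methoxy-5-methylbenzoate; 21 2,4-bis(benzyloxy)-5,6-dimethylbenzoic acid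
Product: 23 (2S,3S)-3-[3-(benzyloxy)-2-[(benzyloxy)carbonyl]-5-methoxy-6-methylphenyl]-2-hydroxybutyl 2,4-bis(benzyloxy)-5,6-dimethylbenzoate, via aroyl chloride 22 (not isolated)
Conditions: 21, (COCl)2, DMF (cat.), CH2Cl2, 0 °C → rt, evaporate; then 17, pyridine, DMAP (cat.), CH2Cl2, −20 → 0 °C
Reagents that add atoms: none
Why: Acid chloride formation followed by DMAP-catalysed nucleophilic acyl substitution; the di-ortho-substituted aroyl chloride should react only with the unhindered primary hydroxyl, the secondary one being flanked by the branched benzylic carbon.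

Step 16
Reactants: 23 (2S,3S)-3-[3-(benzyloxy)-2-[(benzyloxy)carbonyl]-5-methoxy-6-methylphenyl]-2-hydroxybutyl 2,4-bis(benzyloxy)-5,6-dimethylbenzoate
Product: 24 (3S)-3-[3-(benzyloxy)-2-[(benzyloxy)carbonyl]-5-methoxy-6-methylphenyl]-2-oxobutyl 2,4-bis(benzyloxy)-5,6-dimethylbenzoate
Conditions: Dess–Martin periodinane, NaHCO3, CH2Cl2, 0 °C → rt
Reagents that add atoms: none
Why: Dess–Martin oxidation (ligand exchange at pentavalent iodine, then intramolecular proton abstraction) under bicarbonate buffer and without amine base. The C4 hydrogen should lie in the plane of the di-ortho-substituted ring to avoid allylic strain, so it gains little benzylic activation and C4 should keep its configuration; 24 is taken on without storage.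

Step 17
Reactants: 24 (3S)-3-[3-(benzyloxy)-2-[(benzyloxy)carbonyl]-5-methoxy-6-methylphenyl]-2-oxobutyl 2,4-bis(benzyloxy)-5,6-dimethylbenzoate
Product: 25 [(3R,4S)-3,8-dihydroxy-6-methoxy-4,5-dimethyl-1-oxo-3,4-dihydro-1H-isochromen-3-yl]methyl 2,4-dihydroxy-5,6-dimethylbenzoate
Conditions: H2 (1 atm), Pd/C (10% Pd), EtOAc, rt
Reagents that add atoms: none
Why: Hydrogenolysis of the four O-benzyl groups; the freed C1 acid adds to the C3 ketone (ring-chain tautomerism of a δ-keto acid, 6-exo-trig). The hemiketal should settle as the epimer with the anomeric hydroxyl axial and trans to the pseudo-axial C4 methyl, which is 3R; a neutral aprotic solvent avoids dehydration to the isocoumarin and pseudo-ester formation.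

## Compound list

1 | dimethyl (S)-malate | COC(=O)C[C@H](O)C(=O)OC | starting material
2 | dimethyl (2S,3R)-2-hydroxy-3-methylbutanedioate | COC(=O)[C@H](C)[C@H](O)C(=O)OC | intermediate
3 | methyl (2R,3S)-3,4-dihydroxy-2-methylbutanoate | COC(=O)[C@H](C)[C@H](O)CO | intermediate
4 | methyl (2R)-2-[(4S)-2,2-dimethyl-1,3-dioxolan-4-yl]propanoate | COC(=O)[C@H](C)[C@H]1COC(C)(C)O1 | intermediate
5 | (2R)-2-[(4S)-2,2-dimethyl-1,3-dioxolan-4-yl]propanoic acid | OC(=O)[C@H](C)[C@H]1COC(C)(C)O1 | intermediate
6 | (2R)-2-[(4S)-2,2-dimethyl-1,3-dioxolan-4-yl]-1-(imidazol-1-yl)propan-1-one | O=C(n1ccnc1)[C@H](C)[C@H]1COC(C)(C)O1 | intermediate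
7 | 2,2,6-trimethyl-4H-1,3-dioxin-4-one | CC1=CC(=O)OC(C)(C)O1 | starting material
8 | propanoyl chloride | CCC(=O)Cl | starting material
9 | 2,2-dimethyl-6-(2-oxobutyl)-4H-1,3-dioxin-4-one | CCC(=O)CC1=CC(=O)OC(C)(C)O1 | intermediate
10 | 6-[(5R)-5-[(4S)-2,2-dimethyl-1,3-dioxolan-4-yl]-3-methyl-2,4-dioxohexyl]-2,2-dimethyl-4H-1,3-dioxin-4-one | CC1(C)OC(=O)C=C(CC(=O)C(C)C(=O)[C@H](C)[C@H]2COC(C)(C)O2)O1 | intermediate
11 | benzyl alcohol | OCc1ccccc1 | starting material
12 | (8R)-8-[(4S)-2,2-dimethyl-1,3-dioxolan-4-yl]-6-methylnon-1-ene-1,3,5,7-tetrone (acylketene) | O=C=CC(=O)CC(=O)C(C)C(=O)[C@H](C)[C@H]1COC(C)(C)O1 | intermediate (not isolated)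
13 | benzyl (8R)-8-[(4S)-2,2-dimethyl-1,3-dioxolan-4-yl]-6-methyl-3,5,7-trioxononanoate | O=C(CC(=O)CC(=O)C(C)C(=O)[C@H](C)[C@H]1COC(C)(C)O1)OCc1ccccc1 | intermediate (not isolated)
14 | benzyl 6-[(1S)-1-[(4S)-2,2-dimethyl-1,3-dioxolan-4-yl]ethyl]-2,4-dihydroxy-5-methylbenzoate | Cc1c(O)cc(O)c(C(=O)OCc2ccccc2)c1[C@H](C)[C@H]1COC(C)(C)O1 | intermediate
15 | benzyl 6-[(1S)-1-[(4S)-2,2-dimethyl-1,3-dioxolan-4-yl]ethyl]-2-hydroxy-4-methoxy-5-methylbenzoate | COc1cc(O)c(C(=O)OCc2ccccc2)c(c1C)[C@H](C)[C@H]1COC(C)(C)O1 | intermediate
16 | benzyl 2-(benzyloxy)-6-[(1S)-1-[(4S)-2,2-dimethyl-1,3-dioxolan-4-yl]ethyl]-4-methoxy-5-methylbenzoate | COc1cc(OCc2ccccc2)c(C(=O)OCc2ccccc2)c(c1C)[C@H](C)[C@H]1COC(C)(C)O1 | intermediate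
17 | benzyl 2-(benzyloxy)-6-[(2S,3S)-3,4-dihydroxybutan-2-yl]-4-methoxy-5-methylbenzoate | COc1cc(OCc2ccccc2)c(C(=O)OCc2ccccc2)c(c1C)[C@H](C)[C@H](O)CO | intermediate
18 | 4,5-dimethylbenzene-1,3-diol (4,5-dimethylresorcinol) | Cc1cc(O)cc(O)c1C | starting material
19 | 2,4-dihydroxy-5,6-dimethylbenzaldehyde | O=Cc1c(O)cc(O)c(C)c1C | intermediate
20 | 2,4-bis(benzyloxy)-5,6-dimethylbenzaldehyde | O=Cc1c(OCc2ccccc2)cc(OCc2ccccc2)c(C)c1C | intermediate
21 | 2,4-bis(benzyloxy)-5,6-dimethylbenzoic acid | OC(=O)c1c(OCc2ccccc2)cc(OCc2ccccc2)c(C)c1C | intermediate
22 | 2,4-bis(benzyloxy)-5,6-dimethylbenzoyl chloride | O=C(Cl)c1c(OCc2ccccc2)cc(OCc2ccccc2)c(C)c1C | intermediate (not isolated)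
23 | (2S,3S)-3-[3-(benzyloxy)-2-[(benzyloxy)carbonyl]-5-methoxy-6-methylphenyl]-2-hydroxybutyl 2,4-bis(benzyloxy)-5,6-dimethylbenzoate | COc1cc(OCc2ccccc2)c(C(=O)OCc2ccccc2)c(c1C)[C@H](C)[C@H](O)COC(=O)c1c(OCc2ccccc2)cc(OCc2ccccc2)c(C)c1C | intermediate
24 | (3S)-3-[3-(benzyloxy)-2-[(benzyloxy)carbonyl]-5-methoxy-6-methylphenyl]-2-oxobutyl 2,4-bis(benzyloxy)-5,6-dimethylbenzoate | COc1cc(OCc2ccccc2)c(C(=O)OCc2ccccc2)c(c1C)[C@H](C)C(=O)COC(=O)c1c(OCc2ccccc2)cc(OCc2ccccc2)c(C)c1C | intermediate
25 | [(3R,4S)-3,8-dihydroxy-6-methoxy-4,5-dimethyl-1-oxo-3,4-dihydro-1H-isochromen-3-yl]methyl 2,4-dihydroxy-5,6-dimethylbenzoate | COc1cc(O)c2c(c1C)[C@H](C)[C@](O)(COC(=O)c1c(O)cc(O)c(C)c1C)OC2=O | target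

## Step count and least certain steps

Total step count: 17. Longest linear sequence: 13 steps (1, 2, 3, 4, 5, 7, 8, 9, 10, 11, 15, 16, 17); step 6 and steps 12 to 14 are side branches.

**Step 8 (key step).** Two processes are most likely to go wrong. The first is capture of the acylketene by an enol oxygen of its own β-diketone (closure to a pyranone) before benzyl alcohol adds. The second is a slow aldol at the doubly α-branched C4a ketone, which would leave the triketo ester in base long enough for retro-Claisen cleavage at the methylated β-diketone or for enolisation towards C4, with loss of configuration or β-elimination of the dioxolane oxygen. Fallback, from 10 to 15, without any ketene: 10 is treated with Et3N in CH2Cl2 at room temperature, so that the dioxinone ring carbon next to its carbonyl adds to the C4a ketone and the adduct aromatises with the dioxinone intact to the benzodioxinone 5-[(1S)-1-[(4S)-2,2-dimethyl-1,3-dioxolan-4-yl]ethyl]-7-hydroxy-2,2,6-trimethyl-4H-1,3-benzodioxin-4-one F1. Its only free phenol is methylated (MeI, K2CO3, acetone) to the 7-methoxy benzodioxinone F2. BnONa (from 11 and NaH, THF, 0 °C) then opens the benzodioxinone with loss of acetone and should give 15 directly; this also removes the selectivity question of step 9.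

**Step 7.** The likely failure is proton transfer in place of acylation: the dianion deprotonates the α-branched acyl imidazole, which would scramble the future C4 centre or eliminate the dioxolane oxygen, and the hindered secondary carbon nucleophile favours this. Fallback, from 4 and 9 to 10, by aldol addition and oxidation: 4 is reduced with iBu2AlH (CH2Cl2, −78 °C) to (2R)-2-[(4S)-2,2-dimethyl-1,3-dioxolan-4-yl]propanal F3, which is added at −78 °C to the dianion of 9 (LiN(iPr)2, THF). This should give the β-hydroxy ketone 6-[5-[(4S)-2,2-dimethyl-1,3-dioxolan-4-yl]-4-hydroxy-3-methyl-2-oxohexyl]-2,2-dimethyl-4H-1,3-dioxin-4-one F4 as a mixture at the two new centres, both of which disappear later. Oxidation of F4 with Dess–Martin periodinane gives 10.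

**Step 15.** The likely failures are acylation of the secondary hydroxyl and, because the di-ortho-substituted acyl chloride reacts slowly, attack of the free C3 hydroxyl on the C1 benzyl ester (lactonisation with loss of benzyl alcohol) or later migration of the aroyl group. Fallback, from 17 to 24, which removes the secondary hydroxyl before the slow acylation: 17 is silylated at the primary hydroxyl (tBuMe2SiCl, imidazole, CH2Cl2, 0 °C) to benzyl 2-(benzyloxy)-6-[(2S,3S)-4-{[tert-butyl(dimethyl)silyl]oxy}-3-hydroxybutan-2-yl]-4-methoxy-5-methylbenzoate F5. Oxidation (Dess–Martin periodinane, NaHCO3) gives the silyloxy ketone benzyl 2-(benzyloxy)-6-[(2S)-4-{[tert-butyl(dimethyl)silyl]oxy}-3-oxobutan-2-yl]-4-methoxy-5-methylbenzoate F6, which has no hydroxyl left to lactonise. HF·pyridine (THF/pyridine, 0 °C) frees the hydroxy ketone benzyl 2-(benzyloxy)-6-[(2S)-4-hydroxy-3-oxobutan-2-yl]-4-methoxy-5-methylbenzoate F7, and acylation of F7 with 22 (pyridine, DMAP) gives 24.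

**Step 1.** The likely failure is incomplete facial selectivity in the enolate methylation together with incomplete separation of the syn isomer. The later oxidation at C3 turns that isomer into the enantiomer of the target, so the fault shows up as erosion of enantiomeric purity. Fallback, from 3 to 4, by purification through a rigid ring: crude 3 is lactonised (TsOH cat., CH2Cl2) to (3R,4S)-4-hydroxy-3-methyloxolan-2-one F8, the diastereomeric lactones are separated by chromatography or crystallisation, and pure F8 is reopened and protected in one operation (Me2C(OMe)2, MeOH, TsOH cat.) to give 4.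

## Further compounds

F1 | step 8 | 5-[(1S)-1-[(4S)-2,2-dimethyl-1,3-dioxolan-4-yl]ethyl]-7-hydroxy-2,2,6-trimethyl-4H-1,3-benzodioxin-4-one | Cc1c(O)cc2OC(C)(C)OC(=O)c2c1[C@H](C)[C@H]1COC(C)(C)O1
F2 | step 8 | 5-[(1S)-1-[(4S)-2,2-dimethyl-1,3-dioxolan-4-yl]ethyl]-7-methoxy-2,2,6-trimethyl-4H-1,3-benzodioxin-4-one | COc1cc2OC(C)(C)OC(=O)c2c(c1C)[C@H](C)[C@H]1COC(C)(C)O1
F3 | step 7 | (2R)-2-[(4S)-2,2-dimethyl-1,3-dioxolan-4-yl]propanal | O=C[C@H](C)[C@H]1COC(C)(C)O1
F4 | step 7 | 6-[5-[(4S)-2,2-dimethyl-1,3-dioxolan-4-yl]-4-hydroxy-3-methyl-2-oxohexyl]-2,2-dimethyl-4H-1,3-dioxin-4-one (C5 of the chain as in F3, C3 and C4 as mixtures) | CC1(C)OC(=O)C=C(CC(=O)C(C)C(O)[C@H](C)[C@H]2COC(C)(C)O2)O1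
F5 | step 15 | benzyl 2-(benzyloxy)-6-[(2S,3S)-4-{[tert-butyl(dimethyl)silyl]oxy}-3-hydroxybutan-2-yl]-4-methoxy-5-methylbenzoate | COc1cc(OCc2ccccc2)c(C(=O)OCc2ccccc2)c(c1C)[C@H](C)[C@H](O)CO[Si](C)(C)C(C)(C)C
F6 | step 15 | benzyl 2-(benzyloxy)-6-[(2S)-4-{[tert-butyl(dimethyl)silyl]oxy}-3-oxobutan-2-yl]-4-methoxy-5-methylbenzoate | COc1cc(OCc2ccccc2)c(C(=O)OCc2ccccc2)c(c1C)[C@H](C)C(=O)CO[Si](C)(C)C(C)(C)C
F7 | step 15 | benzyl 2-(benzyloxy)-6-[(2S)-4-hydroxy-3-oxobutan-2-yl]-4-methoxy-5-methylbenzoate | COc1cc(OCc2ccccc2)c(C(=O)OCc2ccccc2)c(c1C)[C@H](C)C(=O)CO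
F8 | step 1 | (3R,4S)-4-hydroxy-3-methyloxolan-2-one | O=C1[C@H](C)[C@H](O)CO1
A1 | alternative 1 | [(3R,4S)-8-(benzyloxy)-3-hydroxy-6-methoxy-4,5-dimethyl-1-oxo-3,4-dihydro-1H-isochromen-3-yl]methyl 2,4-bis(benzyloxy)-5,6-dimethylbenzoate | COc1cc(OCc3ccccc3)c2c(c1C)[C@H](C)[C@](O)(COC(=O)c1c(OCc3ccccc3)cc(OCc3ccccc3)c(C)c1C)OC2=O
A2 | alternative 1 | [(3S)-7-(benzyloxy)-2-hydroxy-5-methoxy-3,4-dimethyl-1-oxo-2,3-dihydro-1H-inden-2-yl]methyl 2,4-bis(benzyloxy)-5,6-dimethylbenzoate (either C2 epimer) | COc1cc(OCc3ccccc3)c2c(c1C)[C@H](C)C(O)(COC(=O)c1c(OCc3ccccc3)cc(OCc3ccccc3)c(C)c1C)C2=O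
A3 | alternative 2 | (3S)-3-[3-(benzyloxy)-2-[(benzyloxy)carbonyl]-5-methoxy-6-methylphenyl]-2-oxobutyl 2,4-dihydroxy-5,6-dimethylbenzoate | COc1cc(OCc2ccccc2)c(C(=O)OCc2ccccc2)c(c1C)[C@H](C)C(=O)COC(=O)c1c(O)cc(O)c(C)c1C
A4 | alternative 2 | (3S)-3-[3-(benzyloxy)-2-[(benzyloxy)carbonyl]-5-methoxy-6-methylphenyl]-2-oxobutyl but-2-ynoate | COc1cc(OCc2ccccc2)c(C(=O)OCc2ccccc2)c(c1C)[C@H](C)C(=O)COC(=O)C#CC
A5 | alternative 2 | 1-methoxy-1,3-bis(trimethylsilyloxy)penta-1,3-diene | COC(O[Si](C)(C)C)=CC(O[Si](C)(C)C)=CC
A6 | alternative 3 | (2R,3S)-3-[2-[(benzyloxy)carbonyl]-3-hydroxy-5-methoxy-6-methylphenyl]-2-[(triethylsilyl)oxy]butyl 2,4-bis(benzyloxy)-5,6-dimethylbenzoate | COc1cc(O)c(C(=O)OCc2ccccc2)c(c1C)[C@H](C)[C@@H](O[Si](CC)(CC)CC)COC(=O)c1c(OCc2ccccc2)cc(OCc2ccccc2)c(C)c1C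
A7 | alternative 3 | benzyl (4S,5R)-6-{[2,4-bis(benzyloxy)-5,6-dimethylbenzoyl]oxy}-4-methyl-5-[(triethylsilyl)oxy]hex-2-ynoate | O=C(OCc1ccccc1)C#C[C@H](C)[C@@H](O[Si](CC)(CC)CC)COC(=O)c1c(OCc2ccccc2)cc(OCc2ccccc2)c(C)c1C
A8 | alternative 3 | 1,3-dimethoxy-1-(trimethylsilyloxy)penta-1,3-diene | COC(O[Si](C)(C)C)=CC(OC)=CC
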